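**Retrosynthetic overview**

1. Target 22 comes from its 5,7-bis-MOM ether 21 by acetal cleavage; nothing else follows the key step.
2. 21 is cut at C3–C4, O1–C8a and C8–CH3 into Weinreb amide 6 and (R)-chlorohydrin 13. Ring C (the dihydropyranone) is the only ring formed and it is formed last; rings A and B are carried through as the benzene rings of 5-fluororesorcinol and 2,4-dibromoanisole.
3. Enabling feature: on ring A the ring oxygen O1 (on C8a) and the methyl group (on C8) sit on neighbouring carbons beside the oxygenated C7. This is the print of a C8≡C8a aryne (a 3-alkoxyaryne) that takes an O-nucleophile at C8a and an electrophile (MeI) at C8. C4, on the adjoining C4a, holds the O1–C2–C3 chain, so the C2 alkoxide reaches C8a through a six-membered ring.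
4. 6 comes from 5-fluororesorcinol by MOM protection and two directed ortho-metalations (prenyl between the acetal oxygens, amide next to fluorine). 13 comes from 2,4-dibromoanisole by prenylation, chloroacetylation and asymmetric transfer hydrogenation, which sets the only stereocentre: (R) in 13 becomes (S) at C2 with the same spatial arrangement, because only the CIP ranking changes.

Key step: step 7

Assumption: 5-fluorobenzene-1,3-diol, 2,4-dibromoanisole, prenyl bromide, N-methoxy-N-methylcarbamoyl chloride and 2-chloro-N-methoxy-N-methylacetamide are taken as commercial; the target is the (2S)-flavanone, as read from the SMILES.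

**Route**

Step 1
Reactants: 1 5-fluorobenzene-1,3-diol
Product: 2 1-fluoro-3,5-bis(methoxymethoxy)benzene
Conditions: NaH (2.4 equiv), MOMCl (2.4 equiv), DMF, 0 °C to rt
Reagents that add atoms: chloromethyl methyl ether, COCCl
Why: Williamson-type O-alkylation of both phenoxides installs acetal groups that later direct metalation and are removable by mild acid; no stereocentre is involved.

Step 2
Reactants: 2 1-fluoro-3,5-bis(methoxymethoxy)benzene
Product: 4 5-fluoro-1,3-bis(methoxymethoxy)-2-(3-methylbut-2-en-1-yl)benzene, via aryllithium 3 (not isolated)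
Conditions: n-BuLi (1.1 equiv), THF, −20 to 0 °C; CuBr·SMe2 (10 mol %), prenyl bromide, −78 °C to rt
Reagents that add atoms: prenyl bromide, CC(C)=CCBr
Why: Directed ortho-metalation with n-BuLi should occur at the carbon flanked by both OMOM groups (double coordination outweighs the fluorine-flanked site), and copper-catalysed allylic substitution at the unhindered terminus of prenyl bromide then gives the linear prenyl arene.

Step 3
Reactants: 4 5-fluoro-1,3-bis(methoxymethoxy)-2-(3-methylbut-2-en-1-yl)benzene
Product: 6 6-fluoro-N-methoxy-2,4-bis(methoxymethoxy)-N-methyl-3-(3-methylbut-2-en-1-yl)benzamide, via aryllithium 5 (not isolated)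
Conditions: n-BuLi (1.1 equiv), THF, −78 °C; cannulated into ClC(O)N(OMe)Me (1.5 equiv), THF, −78 °C; aq. NH4Cl
Reagents that add atoms: N-methoxy-N-methylcarbamoyl chloride, CON(C)C(Cl)=O
Why: Directed ortho-metalation at one of the two equivalent ring hydrogens flanked by F and OMOM (the only ring C–H type left), followed by acylation of the aryllithium with the carbamoyl chloride (Weinreb amide synthesis); holding −78 °C keeps the ortho-fluoroaryllithium from losing LiF.

Step 4
Reactants: 7 2,4-dibromo-1-methoxybenzene
Product: 9 4-bromo-1-methoxy-2-(3-methylbut-2-en-1-yl)benzene, via aryllithium 8 (not isolated)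
Conditions: n-BuLi (1.0 equiv), Et2O, −78 °C; CuBr·SMe2 (10 mol %), prenyl bromide, −78 °C to rt
Reagents that add atoms: prenyl bromide, CC(C)=CCBr
Why: Bromine–lithium exchange should be selective for the bromine ortho to the methoxy group (coordination and inductive stabilisation of the aryllithium), and copper-catalysed allylic substitution then delivers the linear prenyl group.

Step 5
Reactants: 9 4-bromo-1-methoxy-2-(3-methylbut-2-en-1-yl)benzene
Product: 12 2-chloro-1-[4-methoxy-3-(3-methylbut-2-en-1-yl)phenyl]ethan-1-one, via aryllithium 10 (not isolated), via lithium hemiaminal 11 (not isolated)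
Conditions: n-BuLi (1.05 equiv), THF, −78 °C; ClCH2C(O)N(OMe)Me, −78 °C; 1 M HCl, 0 °C
Reagents that add atoms: 2-chloro-N-methoxy-N-methylacetamide, CON(C)C(=O)CCl
Why: Bromine–lithium exchange followed by Weinreb ketone synthesis, in which the chelated tetrahedral adduct prevents over-addition and the C–Cl bond survives at −78 °C.

Step 6
Reactants: 12 2-chloro-1-[4-methoxy-3-(3-methylbut-2-en-1-yl)phenyl]ethan-1-one
Product: 13 (1R)-2-chloro-1-[4-methoxy-3-(3-methylbut-2-en-1-yl)phenyl]ethan-1-ol
Conditions: RuCl[(S,S)-TsDPEN](p-cymene) (1 mol %), HCO2H/Et3N (5:2), EtOAc, 25 °C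
Reagents that add atoms: none
Why: Noyori-type asymmetric transfer hydrogenation, in which the (S,S)-catalyst should deliver hydride to the same ketone face as for acetophenones and so set the (R)-carbinol under catalyst control (R because CH2Cl outranks aryl), without touching the prenyl alkene or the C–Cl bond.

Step 7
Reactants: 13 (1R)-2-chloro-1-[4-methoxy-3-(3-methylbut-2-en-1-yl)phenyl]ethan-1-ol; 6 6-fluoro-N-methoxy-2,4-bis(methoxymethoxy)-N-methyl-3-(3-methylbut-2-en-1-yl)benzamide
Product: 21 (2S)-2-[4-methoxy-3-(3-methylbut-2-en-1-yl)phenyl]-5,7-bis(methoxymethoxy)-8-methyl-6-(3-methylbut-2-en-1-yl)-2,3-dihydro-4H-1-benzopyran-4-one, via lithium alkoxide 14 (not isolated), via dilithio reagent 15 (not isolated), via tetrahedral adduct 16 (not isolated), via ring-lithiated adduct 17 (not isolated), via aryne 18 (not isolated), via cyclised aryllithium 19 (not isolated), via methylated hemiaminal salt 20 (not isolated)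
Conditions: 13, n-BuLi (1.0 equiv), THF, −78 °C; LiDBB (2.0 equiv, titrated), −78 °C; 6 (0.85 equiv), −78 °C; s-BuLi (1.1 equiv to 6), −78 to −10 °C; MeI (3 equiv), −40 to 0 °C; aq. NH4Cl, 0 °C
Reagents that add atoms: iodomethane, CI
Why: Proposed new method: O-deprotonation and reductive C–Cl lithiation turn 13 into the β-oxido alkyllithium 15, which adds to the Weinreb amide 6 to give the chelated tetrahedral adduct 16 (C3–C4 bond); s-BuLi then removes the only ring hydrogen of ring A (C8–H, flanked by F and OMOM) to give 17, which on warming loses LiF to the C8≡C8a aryne 18, whose tethered C2 alkoxide adds to C8a (O1–C8a bond) to leave the C8 aryllithium 19, which is methylated by MeI to 20 before the hemiaminal collapses to the ketone on work-up. The closest known reaction types are the acylation of organolithiums by Weinreb amides, the benzyne cyclisation of tethered alkoxides to chromans and dihydrobenzofurans, and the nucleophile/electrophile 1,2-difunctionalisation of 3-alkoxyarynes; what is new is their merger in one flask on a tetrahedral amide adduct, which keeps C4 at the ketone oxidation level yet unreactive. The pyranone ring closes in a 6-exo-dig mode, the alkoxide attacking the in-plane π bond of the aryne at the carbon next to the tether, whereas attack by the C4 oxide would need a four-membered ring and is not expected. No stereocentre of the product is created: C2 comes from 13, none of its bonds is made or broken, so its configuration should be retained (spatially unchanged, descriptor S in 21), and the hemiaminal centre at C4 is transient. The regiochemistry needed (O at C8a, CH3 at C8) is secured twice, by the tether and by the C7 OMOM group beside the triple bond, which makes C8a the more electrophilic aryne carbon and stabilises the carbanion at C8 between two oxygens. Chemoselectivity rests on the absence of any other ring hydrogen on ring A and of any N–H proton source in the flask, so that 19 survives until it meets MeI.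

Step 8
Reactants: 21 (2S)-2-[4-methoxy-3-(3-methylbut-2-en-1-yl)phenyl]-5,7-bis(methoxymethoxy)-8-methyl-6-(3-methylbut-2-en-1-yl)-2,3-dihydro-4H-1-benzopyran-4-one
Product: 22 (2S)-5,7-dihydroxy-2-[4-methoxy-3-(3-methylbut-2-en-1-yl)phenyl]-8-methyl-6-(3-methylbut-2-en-1-yl)-2,3-dihydro-4H-1-benzopyran-4-one
Conditions: HCl (3 M aq.), MeOH, 40–50 °C, short reaction time
Reagents that add atoms: none
Why: Acid-catalysed acetal cleavage (transacetalisation to methanol) frees both phenols under conditions that should leave the aryl methyl ether, both prenyl groups and the C2 stereocentre untouched.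

**Compound list**

1 | 5-fluorobenzene-1,3-diol (5-fluororesorcinol) | Oc1cc(O)cc(F)c1 | starting material
2 | 1-fluoro-3,5-bis(methoxymethoxy)benzene | COCOc1cc(F)cc(OCOC)c1 | intermediate
3 | [4-fluoro-2,6-bis(methoxymethoxy)phenyl]lithium | [Li]c1c(OCOC)cc(F)cc1OCOC | intermediate (not isolated)
4 | 5-fluoro-1,3-bis(methoxymethoxy)-2-(3-methylbut-2-en-1-yl)benzene | CC(C)=CCc1c(OCOC)cc(F)cc1OCOC | intermediate
5 | [6-fluoro-2,4-bis(methoxymethoxy)-3-(3-methylbut-2-en-1-yl)phenyl]lithium | CC(C)=CCc1c(OCOC)cc(F)c([Li])c1OCOC | intermediate (not isolated)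
6 | 6-fluoro-N-methoxy-2,4-bis(methoxymethoxy)-N-methyl-3-(3-methylbut-2-en-1-yl)benzamide | CON(C)C(=O)c1c(F)cc(OCOC)c(CC=C(C)C)c1OCOC | intermediate
7 | 2,4-dibromo-1-methoxybenzene (2,4-dibromoanisole) | COc1ccc(Br)cc1Br | starting material
8 | (5-bromo-2-methoxyphenyl)lithium | COc1ccc(Br)cc1[Li] | intermediate (not isolated)
9 | 4-bromo-1-methoxy-2-(3-methylbut-2-en-1-yl)benzene | COc1ccc(Br)cc1CC=C(C)C | intermediate
10 | [4-methoxy-3-(3-methylbut-2-en-1-yl)phenyl]lithium | COc1ccc([Li])cc1CC=C(C)C | intermediate (not isolated)
11 | lithium 2-chloro-1-[methoxy(methyl)amino]-1-[4-methoxy-3-(3-methylbut-2-en-1-yl)phenyl]ethan-1-olate | COc1ccc(C(O[Li])(CCl)N(C)OC)cc1CC=C(C)C | intermediate (not isolated)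
12 | 2-chloro-1-[4-methoxy-3-(3-methylbut-2-en-1-yl)phenyl]ethan-1-one | COc1ccc(C(=O)CCl)cc1CC=C(C)C | intermediate
13 | (1R)-2-chloro-1-[4-methoxy-3-(3-methylbut-2-en-1-yl)phenyl]ethan-1-ol | COc1ccc([C@@H](O)CCl)cc1CC=C(C)C | intermediate
14 | lithium alkoxide of 13 | COc1ccc([C@@H](O[Li])CCl)cc1CC=C(C)C | intermediate (not isolated)
15 | C,O-dilithio reagent LiCH2–CH(OLi)Ar from 13, carbinol configuration unchanged | COc1ccc([C@@H](O[Li])C[Li])cc1CC=C(C)C | intermediate (not isolated)
16 | dilithium tetrahedral adduct of 15 and 6 (N,O-hemiaminal at C4, both epimers) | COc1ccc([C@@H](O[Li])CC(O[Li])(N(C)OC)c2c(F)cc(OCOC)c(CC=C(C)C)c2OCOC)cc1CC=C(C)C | intermediate (not isolated)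
17 | adduct 16 lithiated at the ring carbon between F and OMOM (future C8) | COc1ccc([C@@H](O[Li])CC(O[Li])(N(C)OC)c2c(F)c([Li])c(OCOC)c(CC=C(C)C)c2OCOC)cc1CC=C(C)C | intermediate (not isolated)
18 | C8≡C8a aryne from 17 by loss of LiF | COc1ccc([C@@H](O[Li])CC(O[Li])(N(C)OC)C2=C(OCOC)C(CC=C(C)C)=C(OCOC)C#C2)cc1CC=C(C)C | intermediate (not isolated)
19 | 8-lithio-2-aryl-chroman bearing the lithium N,O-hemiaminal at C4 | COc1ccc([C@@H]2CC(O[Li])(N(C)OC)c3c(OCOC)c(CC=C(C)C)c(OCOC)c([Li])c3O2)cc1CC=C(C)C | intermediate (not isolated)
20 | 8-methyl lithium N,O-hemiaminal (C4) of 21 | COc1ccc([C@@H]2CC(O[Li])(N(C)OC)c3c(OCOC)c(CC=C(C)C)c(OCOC)c(C)c3O2)cc1CC=C(C)C | intermediate (not isolated)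
21 | (2S)-2-[4-methoxy-3-(3-methylbut-2-en-1-yl)phenyl]-5,7-bis(methoxymethoxy)-8-methyl-6-(3-methylbut-2-en-1-yl)-2,3-dihydro-4H-1-benzopyran-4-one | COc1ccc([C@@H]2CC(=O)c3c(OCOC)c(CC=C(C)C)c(OCOC)c(C)c3O2)cc1CC=C(C)C | intermediate
22 | (2S)-5,7-dihydroxy-2-[4-methoxy-3-(3-methylbut-2-en-1-yl)phenyl]-8-methyl-6-(3-methylbut-2-en-1-yl)-2,3-dihydro-4H-1-benzopyran-4-one | COc1ccc([C@@H]2CC(=O)c3c(O)c(CC=C(C)C)c(O)c(C)c3O2)cc1CC=C(C)C | target

**Step count**

Total steps: 8. Longest linear sequence: 5 steps (1, 2, 3, 7, 8 or 4, 5, 6, 7, 8).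

**Steps most likely to fail**

Step 7 (proposed new method). Several processes may defeat the cascade:
- proton abstraction from 6 by the alkyllithium 15 in place of carbonyl addition;
- β-elimination of 15 to the styrene before it adds to the hindered amide;
- intermolecular capture of the aryne if the lithium alkoxide adds slowly;
- protonation of the cyclised aryllithium before it is methylated, which would leave C8–H.

The fallback uses only known reaction types, sets out from 4 and comes back at 21. Ortho-lithiation of 4 next to fluorine (n-BuLi, THF, −78 °C) and a quench with iodomethane should give 1-fluoro-2-methyl-3,5-bis(methoxymethoxy)-4-(3-methylbut-2-en-1-yl)benzene F1. A second ortho-lithiation at the last ring hydrogen and trapping with N-methoxy-N-methylcarbamoyl chloride should give 2-fluoro-N-methoxy-4,6-bis(methoxymethoxy)-N,3-dimethyl-5-(3-methylbut-2-en-1-yl)benzamide F2. Addition of the dilithio reagent 15 (made from 13 as in step 7) with aqueous work-up should give the β-hydroxy ketone (3S)-1-[2-fluoro-4,6-bis(methoxymethoxy)-3-methyl-5-(3-methylbut-2-en-1-yl)phenyl]-3-hydroxy-3-[4-methoxy-3-(3-methylbut-2-en-1-yl)phenyl]propan-1-one F3. Intramolecular SNAr of its alkoxide on the fluoride activated by the ortho ketone (K2CO3 or Cs2CO3, DMF, rt to 50 °C) then closes the pyranone ring with the C2–O bond untouched and returns to 21. Here the methyl group is placed before ring closure and the aryne is not needed.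

Step 2. Metalation may take place next to fluorine in place of the carbon between the two acetal oxygens; the misplaced aryllithium would lose LiF on warming and the prenyl group would end up at the wrong carbon. The fallback sets out from 2 and comes back at 4, using bromine as a blocking group. Electrophilic dibromination (NBS, 2 equiv, MeCN, 0 °C) should occupy the two carbons ortho to fluorine, each para to one OMOM, and spare the crowded carbon between the acetals, giving 2,4-dibromo-3-fluoro-1,5-bis(methoxymethoxy)benzene F4. Magnesiation of the one remaining ring C–H with TMPMgCl·LiCl (THF, 0 °C to rt; no halogen migration is expected with magnesium) and CuI-catalysed allylation with prenyl bromide should give 1,3-dibromo-2-fluoro-4,6-bis(methoxymethoxy)-5-(3-methylbut-2-en-1-yl)benzene F5. Two successive bromine–lithium exchange and methanol quench cycles (n-BuLi, THF, −78 °C) then remove both bromines and return to 4.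

Step 8. Under Brønsted acid the freed 5- or 7-hydroxyl may add to the neighbouring C6 prenyl alkene (chroman formation), and the prenyl alkenes may take up HCl or methanol. The fallback sets out from 21 and comes back at 22 without a protic acid. Treatment with TMSOTf and 2,2'-bipyridyl (CH2Cl2, 0 °C) should exchange both aryl MOM ethers for silyl ethers, giving (2S)-2-[4-methoxy-3-(3-methylbut-2-en-1-yl)phenyl]-8-methyl-6-(3-methylbut-2-en-1-yl)-5,7-bis(trimethylsilyloxy)-2,3-dihydro-4H-1-benzopyran-4-one F6. Hydrolysis of F6 with water at neutral pH then returns to 22.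

**Further compounds**

F1 | step 7 | 1-fluoro-2-methyl-3,5-bis(methoxymethoxy)-4-(3-methylbut-2-en-1-yl)benzene | CC(C)=CCc1c(OCOC)cc(F)c(C)c1OCOC
F2 | step 7 | 2-fluoro-N-methoxy-4,6-bis(methoxymethoxy)-N,3-dimethyl-5-(3-methylbut-2-en-1-yl)benzamide | CON(C)C(=O)c1c(F)c(C)c(OCOC)c(CC=C(C)C)c1OCOC
F3 | step 7 | (3S)-1-[2-fluoro-4,6-bis(methoxymethoxy)-3-methyl-5-(3-methylbut-2-en-1-yl)phenyl]-3-hydroxy-3-[4-methoxy-3-(3-methylbut-2-en-1-yl)phenyl]propan-1-one | COc1ccc([C@@H](O)CC(=O)c2c(F)c(C)c(OCOC)c(CC=C(C)C)c2OCOC)cc1CC=C(C)C
F4 | step 2 | 2,4-dibromo-3-fluoro-1,5-bis(methoxymethoxy)benzene | COCOc1cc(OCOC)c(Br)c(F)c1Br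
F5 | step 2 | 1,3-dibromo-2-fluoro-4,6-bis(methoxymethoxy)-5-(3-methylbut-2-en-1-yl)benzene | COCOc1c(CC=C(C)C)c(OCOC)c(Br)c(F)c1Br
F6 | step 8 | (2S)-2-[4-methoxy-3-(3-methylbut-2-en-1-yl)phenyl]-8-methyl-6-(3-methylbut-2-en-1-yl)-5,7-bis(trimethylsilyloxy)-2,3-dihydro-4H-1-benzopyran-4-one | COc1ccc([C@@H]2CC(=O)c3c(O[Si](C)(C)C)c(CC=C(C)C)c(O[Si](C)(C)C)c(C)c3O2)cc1CC=C(C)C
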